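**Assumption:** ent-kaurane numbering is used for locants; the C2 epimers of 5/6, the spiro-epoxide epimers of 9, and the C8/C16 epimers of 13/17 are carried as mixtures because each converges in a later step. The route is a paper design; no step has been run.

## Retrosynthetic overview

1. Ring D last: C13–C16 bond by 5-exo α-keto radical cyclization of bromoketone 17, which comes from ethyl ketone 16 (an isomer of the target).
2. Ring C: Diels–Alder of butadiene with the spiro alkylidene β-keto lactone 14 sets C8 and C9.
3. Spiro δ-lactone and C10: Ti(III) epoxide-opening radical addition to an acrylate with in situ lactonization (9 → 11), then C8 propionylation and dehydrogenation.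
4. Ring A and the 6,19-methyl acetal: catalytic asymmetric conjugate alkenylation of 3-methylcyclohexenone (sets C4), enolate trapping with orthoformate (C6), ozonolysis/reduction/acetalization (7).
5. Ring order: A (commercial) → tetrahydrofuran acetal → spiro δ-lactone → C → D.

## Route

**Step 1**
Reactants: 1, 3-methylcyclohex-2-en-1-one; 2, hex-1-yne
Product: 3, (S)-trimethyl({3-[(E)-hex-1-en-1-yl]-3-methylcyclohex-1-en-1-yl}oxy)silane
Conditions: 2, DIBAL-H, hexane, 55 °C; then 1, Cu(OTf)2 (5 mol %), chiral sulfonate-NHC·Ag precatalyst (2.5 mol %, enantiomer chosen to give S-3), THF, −30 °C; then TMSOTf, −78 → 0 °C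
Reagents that add atoms: hex-1-yne, CCCCC#C (as the (E)-hexenyl alane); TMSOTf, C[Si](C)(C)OS(=O)(=O)C(F)(F)F
Why: Cu-catalysed asymmetric conjugate addition of the alkenylalane (from hydroalumination) creates the C4 quaternary centre under catalyst control, with the alkenyl group as a masked C19, and O-silylation of the aluminium enolate fixes enolate regiochemistry toward C5.

**Step 2**
Reactants: 3; 4, trimethyl orthoformate
Product: 5, (3S)-2-(dimethoxymethyl)-3-[(E)-hex-1-en-1-yl]-3-methylcyclohexan-1-one (C2 epimers)
Conditions: TMSOTf (5 mol %), CH2Cl2, −78 °C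
Reagents that add atoms: trimethyl orthoformate, COC(OC)OC
Why: Mukaiyama-type addition of the silyl enol ether to the dimethoxycarbenium ion installs C6 at the aldehyde oxidation level regiospecifically at C5; the C5 configuration is corrected in step 4.

**Step 3**
Reactants: 5
Product: 6, (1R)-2-(dimethoxymethyl)-1-methyl-3-oxocyclohexane-1-carbaldehyde (C2 epimers)
Conditions: O3, CH2Cl2/MeOH, −78 °C; then Me2S
Reagents that add atoms: ozone, [O-][O+]=O
Why: Ozonolysis of the only C=C unmasks the C19 aldehyde while the ketone and acetal are inert.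

**Step 4**
Reactants: 6
Product: 7, (1S,3aR,7aS)-1-methoxy-3a-methylhexahydroisobenzofuran-7(1H)-one (cis-fused keto acetal, OMe on the convex face, cis to the angular methyl)
Conditions: NaBH4 (0.5 equiv), EtOH/CH2Cl2, −78 °C; then CSA (cat.), CH2Cl2, 4 Å MS, rt
Reagents that add atoms: none
Why: Aldehyde-selective borohydride reduction followed by acid-catalysed transacetalization closes the tetrahydrofuran, and C5 (α to the ketone) and C6 (acetal) equilibrate to the thermodynamic cis-fused bicycle with exo OMe.

**Step 5**
Reactants: 7; 8, trimethylsulfonium iodide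
Product: 9, (1S,3aR,7aR)-1-methoxy-3a-methylhexahydrospiro[isobenzofuran-7,2'-oxirane] (spiro-epoxide epimers)
Conditions: KHMDS, THF, 0 °C → rt
Reagents that add atoms: trimethylsulfonium iodide, C[S+](C)C.[I-]
Why: Corey–Chaykovsky epoxidation adds the C20 methylene to the ketone; the epoxide configuration is irrelevant because C10 becomes a planar radical in step 6.

**Step 6**
Reactants: 9; 10, 2,2,2-trifluoroethyl acrylate
Product: 11, spiro δ-lactone, (1S,3aR,7R,7aR)-1-methoxy-3a-methyloctahydrospiro[isobenzofuran-7,3'-pyran]-6'-one (kaurane 4R,5R,6S,10R)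
Conditions: Cp2TiCl2, Zn, 2,4,6-collidine·HCl, THF, rt
Reagents that add atoms: 2,2,2-trifluoroethyl acrylate, C=CC(=O)OCC(F)(F)F
Why: Ti(III) homolytic epoxide opening gives the tertiary C10 radical, which undergoes Giese addition to the acrylate on the convex face (anti to C6 and axial C19), and the titanium alkoxide lactonizes onto the activated ester, setting the C10 spiro centre.

**Step 7**
Reactants: 11; 12, N-methoxy-N-methylpropanamide
Product: 13, C8-propanoyl β-keto lactone (C8 epimers/enol)
Conditions: LDA, THF, −78 °C; then 12, −78 → 0 °C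
Reagents that add atoms: N-methoxy-N-methylpropanamide, CCC(=O)N(C)OC
Why: Claisen-type C-acylation of the lactone lithium enolate with a Weinreb amide stops at the stable tetrahedral chelate and delivers the β-keto lactone (C15–C17 installed).

**Step 8**
Reactants: 13
Product: 14, spiro 3-propanoyl-5,6-dihydro-2H-pyran-2-one (C8=C9 alkylidene β-keto lactone)
Conditions: PhSeCl, pyridine, CH2Cl2, 0 °C; then 30% H2O2, 0 °C (used crude)
Reagents that add atoms: none
Why: α-Selenenylation of the β-dicarbonyl and selenoxide syn-elimination toward the only β-hydrogens (C9) gives the doubly activated dienophile.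

**Step 9**
Reactants: 14; 15, buta-1,3-diene
Product: 16, cis-fused cyclohexene/δ-lactone Diels–Alder adduct (kaurane 4R,5R,6S,8S,9S,10R; C12=C13 alkene, C8 propanoyl)
Conditions: 15 (excess), ZnCl2, CH2Cl2/Et2O, 0 °C → rt, sealed tube
Reagents that add atoms: buta-1,3-diene, C=CC=C
Why: Lewis-acid-catalysed Diels–Alder on the chelated alkylidene β-keto lactone adds suprafacially, setting C8 and C9 together, on the lactone face syn to C1H2 and anti to the bulkier C5–C6 flank of the spiro centre.

**Step 10**
Reactants: 16
Product: 17, C16 α-bromo ketone (C16 epimers)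
Conditions: LiHMDS, TMSCl, THF, −78 °C; then NBS, −78 → 0 °C
Reagents that add atoms: N-bromosuccinimide, O=C1CCC(=O)N1Br
Why: C16 is the only enolizable position (C8 is quaternary), and bromination of the silyl enol ether with NBS leaves the ring alkene untouched.

**Step 11**
Reactants: 17
Product: 18, ludongnin H (kaurane 4R,5R,6S,8S,9S,10R,13R,16S)
Conditions: Bu3SnH (syringe pump), AIBN, PhH (5 mM), 80 °C; then DBU, PhMe, rt
Reagents that add atoms: none
Why: The tin-generated α-keto radical undergoes 5-exo-trig cyclization onto C13 from the only face the axial C8 acyl tether can reach (fixing C13), H-transfer caps C12, and DBU epimerizes C16 to the more stable exo methyl (syn to C14).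

## Compound list

1 | 3-methylcyclohex-2-en-1-one | CC1=CC(=O)CCC1 | starting material
2 | hex-1-yne | CCCCC#C | starting material
3 | (S)-trimethyl({3-[(E)-hex-1-en-1-yl]-3-methylcyclohex-1-en-1-yl}oxy)silane | CCCC/C=C/[C@]1(C)CCCC(O[Si](C)(C)C)=C1 | intermediate
4 | trimethyl orthoformate | COC(OC)OC | starting material
5 | (3S)-2-(dimethoxymethyl)-3-[(E)-hex-1-en-1-yl]-3-methylcyclohexan-1-one (C2 epimers) | CCCC/C=C/[C@]1(C)CCCC(=O)C1C(OC)OC | intermediate
6 | (1R)-2-(dimethoxymethyl)-1-methyl-3-oxocyclohexane-1-carbaldehyde (C2 epimers) | O=C[C@]1(C)CCCC(=O)C1C(OC)OC | intermediate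
7 | (1S,3aR,7aS)-1-methoxy-3a-methylhexahydroisobenzofuran-7(1H)-one | CO[C@H]1OC[C@]2(C)CCCC(=O)[C@H]12 | intermediate
8 | trimethylsulfonium iodide | C[S+](C)C.[I-] | starting material
9 | (1S,3aR,7aR)-1-methoxy-3a-methylhexahydrospiro[isobenzofuran-7,2'-oxirane] (epoxide epimers) | CO[C@H]1OC[C@]2(C)CCCC3(CO3)[C@H]12 | intermediate
10 | 2,2,2-trifluoroethyl acrylate | C=CC(=O)OCC(F)(F)F | starting material
11 | (1S,3aR,7R,7aR)-1-methoxy-3a-methyloctahydrospiro[isobenzofuran-7,3'-pyran]-6'-one | CO[C@H]1OC[C@]2(C)CCC[C@]3(COC(=O)CC3)[C@H]12 | intermediate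
12 | N-methoxy-N-methylpropanamide | CCC(=O)N(C)OC | starting material
13 | 5'-propanoyl derivative of 11 (β-keto lactone, C8 epimers) | CO[C@H]1OC[C@]2(C)CCC[C@]3(COC(=O)C(C(=O)CC)C3)[C@H]12 | intermediate
14 | 4',5'-didehydro-5'-propanoyl derivative of 11 (alkylidene β-keto lactone) | CO[C@H]1OC[C@]2(C)CCC[C@]3(COC(=O)C(C(=O)CC)=C3)[C@H]12 | intermediate
15 | buta-1,3-diene | C=CC=C | starting material
16 | Diels–Alder adduct (8S,9S; cis-fused cyclohex-12-ene/δ-lactone, C8 propanoyl) | CO[C@H]1OC[C@]2(C)CCC[C@]3(COC(=O)[C@@]4(C(=O)CC)CC=CC[C@H]43)[C@H]12 | intermediate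
17 | C16-bromo derivative of 16 (2-bromopropanoyl, C16 epimers) | CO[C@H]1OC[C@]2(C)CCC[C@]3(COC(=O)[C@@]4(C(=O)C(C)Br)CC=CC[C@H]43)[C@H]12 | intermediate
18 | ludongnin H | CO[C@H]1OC[C@]2(C)CCC[C@]3(COC(=O)[C@@]45C[C@@H](CC[C@H]43)[C@H](C)C5=O)[C@H]12 | target

## Summary

Total steps: 11. Longest linear sequence: 11 (fully linear from 1; all partners commercial).

Three steps most likely to fail, with fallbacks:

1. **Step 11** (α-keto radical: competing 6-endo closure to the bicyclo[2.2.2] isomer, or simple debromination). Fallback: make C16 the nucleophile instead. Convert 16 to its C15 silyl enol ether and close ring D by Pd(II)-mediated oxidative cycloalkenylation onto C12=C13 (exo-selective carbopalladation), then hydrogenate the transposed C11=C12 alkene and epimerize C16.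
2. **Step 9** (neopentyl β-carbon, facial selectivity at the spiro centre, Lewis-acid-sensitive acetal). Fallback: use the far more reactive 2-(tert-butyldimethylsilyloxy)buta-1,3-diene without Lewis acid (oxygen lands at C12). Then convert the C12 silyl enol ether regiospecifically to the enol triflate and reduce it (Pd/formate) to reach the same alkene 16.
3. **Step 6** (Ti(III) radical coupling: diastereoselectivity at C10 and acetal tolerance on a new substrate). Fallback: polar construction of C10. Meinwald rearrangement of 9 to the C10 aldehyde, convex-face Michael addition of its enolate/enamine to methyl acrylate, then NaBH4 reduction and lactonization to 11.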